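The readings are calculated for substances that don't exist; scatter was added.

The teal flask has a large leftover. From 4.00 d on, target stands near 23.5% of the substrate charged, so 76.5% is not target, although 0.90 equiv of partner went in.

| flask | substrate | partner | temperature | remark | time |
|---|---|---|---|---|---|
| teal | 0.50 M | 0.90 equiv | 70 °C | the very flask that is asked about, followed so far |  |
| green | 0.25 M | 0.90 equiv | 76 °C | run made earlier |  |
| flask | 0.50 M | 0.900 equiv | 70 °C |  | 8.0 d |

| run | time / d | target / % | substrate / % |
|---|---|---|---|
| teal | 1.25 | 14.6 | 7.2 |
| teal | 2.50 | 21.5 | 3.1 |
| teal | 4.00 | 25.3 | 5.6 |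
| teal | 5.00 | 24.1 | 5.3 |
| teal | 6.00 | 22.0 | 4.0 |
| teal | 8.00 | 22.6 | 4.0 |
| green | 1.04 | 12.7 | 7.6 |
| green | 2.08 | 13.6 | 6.7 |
| green | 3.00 | 14.1 | 5.4 |
| green | 4.00 | 13.4 | 5.9 |
| green | 5.00 | 13.2 | 7.1 |
| green | 6.00 | 13.8 | 5.6 |

(scatter of a reading: 1 percentage point)

- what is taken out of target is counted as made
- the earlier runs were read with a standard deviation of 1 percentage point
- additions bring no volume worth counting

- south: at 8.0 d add partner, 50.0% of the amount charged, then wait 15 d
- north-west: at 8.0 d raise the temperature by 15 K, then wait 15 d
- west: at 8.0 d take out 90% of the target then present, then wait 15 d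
- north: change nothing and wait 15 d more

1. target, in percent of the substrate first charged, at 8.0 d
2. what to do for the largest gain in target; "none" if nothing gains more than 2 percentage points (south / north-west / west / north / none)
3. target present, with what was taken out counted in, in percent of the substrate first charged, after north-west
4. target present, with what was taken out counted in, in percent of the substrate first charged, after north

Where did the partner go? The green run, at 0.25 M with the same equivalents, holds 13.6%, which is 0.579 of the teal figure. Target per partner is therefore lower in the green run, which differs from the teal run in both concentration and temperature.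

This reckoning reads that as a competition and assumes a plateau without free partner. Each partner meets the pool, meaning charged substrate not yet target, or is lost without it. This reckoning assumes that the share reaching target is c(pool)/(c(pool) + h), with c(pool)/h as a selectivity factor. Summed to the plateau on that assumption, h = [c(partner charged) − c(target)] / ln[c(substrate charged)/c(pool)].

The teal run gives a split concentration 1.24 M, the c(pool) at which, in this reckoning, both fates run equally fast. The green run gives 1.30 M.

What would more partner bring to the teal flask? At the plateau c(pool) is 0.383 M, so this reckoning puts the share at 23.6%. South should therefore gain about 11 percentage points. North, north-west and west add no partner, so this reckoning gives them no gain: it says south, with target staying at 23.5%.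

The forecast differs. It gives 23.2% now, west as best, 17.5% after north-west and 23.2% after north, on the ground that “The plateaus fit two equilibria”.

The flask gives 23.5%, and south is best with 11 points; west gains 0 points. North-west ends at 23.5% and north at 23.5%.

    substrate ⇌ open intermediate (K = 16.0, k = 3.20 × 10⁻⁵ s⁻¹, Ea = 106 kJ mol⁻¹, ΔH = −26.0 kJ mol⁻¹)
    partner → second intermediate (k = 2.00 × 10⁻⁵ s⁻¹, Ea = 121 kJ mol⁻¹)
    open intermediate + second intermediate → target (k = 1.40 × 10⁻⁵ L mol⁻¹ s⁻¹, Ea = 101 kJ mol⁻¹)
    second intermediate → side product (k = 1.40 × 10⁻⁵ s⁻¹, Ea = 115 kJ mol⁻¹)
    (constants at 70 °C)

In this flask, partner turned into second intermediate with a half-life of 0.40 d while open intermediate stood at 77.2% at 0.800 d. By 4.00 d partner stood at 0.0996% of its charge, and target stood at 23.5% at 8.00 d. The scheme forms target from open intermediate, not from the pool; h remains a figure read from plateaus. The split concentration gave south 11 points, against the 11 points found. The neighbour with 3.60 equiv of partner reached 68.6%, and that yield gives h = 1.26 M.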